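**Retrosynthetic overview**
1. Last step: chelation-controlled cleavage of only the 3- and 5-methyl ethers of a 2'-hydroxy-pentamethoxyflavone.
2. Key disconnection: the C2–C1' bond between ring C and ring B. It is made by direct C2–H zincation of a 3-methoxychromone and Negishi coupling with an unprotected o-iodophenol, so no chalcone/Algar–Flynn–Oyamada or Baker–Venkataraman/Allan–Robinson step is used.
3. Ring C: enaminone annulation (one carbon from DMF-DMA) of an o-hydroxyaryl methoxymethyl ketone, so O-3 is present from the start.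
4. Ketone: directed ortho-lithiation of a tetramethoxybenzene and Weinreb acylation, then selective ortho-demethylation.
5. Ring order: ring A is bought, ring C is closed on it, and ring B (bought) is attached last.

Assumption: the target SMILES has no stereocentre, no stereogenic double bond and no hindered axis, so the compound is achiral and "single enantiomer" calls for no stereocontrol.

**Step 1**
Reactants: 1 1,2,3,5-tetramethoxybenzene; 2 N,2-dimethoxy-N-methylacetamide
Product: 4 2-methoxy-1-(2,3,4,6-tetramethoxyphenyl)ethan-1-one, via aryllithium 3 (not isolated)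
Conditions: n-BuLi (1.1 equiv), THF, 0 °C to rt, 1 h; then 2, −78 to 0 °C; 1 M HCl
Reagents that add atoms: n-butyllithium, [Li]CCCC (its lithium stays in 3 only; none of its atoms is left in 4)
Why: Directed ortho-metalation followed by Weinreb ketone synthesis: the two equivalent ring C–H bonds of 1 each lie between two methoxy groups and are lithiated cleanly, and the N-methoxy-N-methylamide stops at single addition, which avoids the decarbonylation that plagues Friedel–Crafts acylation with methoxyacetyl chloride.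

**Step 2**
Reactants: 4 2-methoxy-1-(2,3,4,6-tetramethoxyphenyl)ethan-1-one
Product: 5 1-(2-hydroxy-3,4,6-trimethoxyphenyl)-2-methoxyethan-1-one
Conditions: BCl3 (1.5 equiv), CH2Cl2, −78 to 0 °C, 2 h; H2O
Reagents that add atoms: none
Why: Chelation-controlled Lewis-acid ether cleavage: BCl3 binds the ketone oxygen together with an ortho methoxy oxygen, and chloride removes the methyl of the 2-OMe group, which is pushed out of the ring plane by its 3-OMe neighbour and is therefore the more basic and more strained of the two ortho ethers, while a second cleavage is slow at low temperature.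

**Step 3**
Reactants: 5 1-(2-hydroxy-3,4,6-trimethoxyphenyl)-2-methoxyethan-1-one
Product: 7 3,5,7,8-tetramethoxy-4H-chromen-4-one, via enaminone 6 (not isolated)
Conditions: DMF-DMA (3 equiv), toluene, 110 °C, 6 h; then AcOH, 80 °C, 1 h
Reagents that add atoms: N,N-dimethylformamide dimethyl acetal (DMF-DMA), COC(OC)N(C)C
Why: Enaminone route to chromones: DMF-DMA condenses at the only enolisable carbon (the OCH2 group) to give push-pull enaminone 6, whose beta carbon is then attacked by the neighbouring phenol with loss of dimethylamine (addition-elimination), which closes ring C with O-3 already in place and leaves C2–H free for the key step.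

**Step 4 (key step)**
Reactants: 7 3,5,7,8-tetramethoxy-4H-chromen-4-one; 8 2-iodo-5-methoxyphenol
Product: 12 2-(2-hydroxy-4-methoxyphenyl)-3,5,7,8-tetramethoxy-4H-chromen-4-one, via chromon-2-ylzinc chloride 9 (not isolated), via chlorozinc iodophenolate 10 (not isolated), via chlorozinc flavone phenolate 11 (not isolated)
Conditions: flask A: 7, TMPZnCl·LiCl (1.2 equiv), THF, 25 °C, 2 h; flask B: 8, TMPZnCl·LiCl (1.05 equiv), THF, 0 °C; combine, Pd(OAc)2 (2 mol %), SPhos (4 mol %), 50 °C, 12 h; 1 M HCl
Reagents that add atoms: (2,2,6,6-tetramethylpiperidin-1-yl)zinc chloride–lithium chloride (TMPZnCl·LiCl), CC1(C)CCCC(C)(C)N1[Zn]Cl.[Li+].[Cl-] (its Zn and Cl stay in 9, 10 and 11 only; none of its atoms is left in 12)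
Why: C–H zincation followed by Negishi cross-coupling: with C3 blocked, the mild amide base removes the only acidic proton (C2–H, next to the ring oxygen and the 3-OMe group and beta to the carbonyl) and leaves the far less acidic C6–H alone, the covalent C–Zn bond of 9 does not ring-open, the phenol of 8 is masked in the flask as zinc phenolate 10 so that it cannot protonate 9, and the zerovalent palladium/SPhos catalyst formed in situ couples ortho-substituted aryl iodides and heteroarylzinc chlorides under mild conditions.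

**Step 5**
Reactants: 12 2-(2-hydroxy-4-methoxyphenyl)-3,5,7,8-tetramethoxy-4H-chromen-4-one
Product: 13 3,5,2'-trihydroxy-7,8,4'-trimethoxyflavone [3,5-dihydroxy-2-(2-hydroxy-4-methoxyphenyl)-7,8-dimethoxy-4H-chromen-4-one]
Conditions: AlBr3 (6 equiv), MeCN, 0 to 25 °C, 3 h; then 2 M HCl, 50 °C, 20 min
Reagents that add atoms: none
Why: Chelation-controlled Lewis-acid ether cleavage: only the 3- and 5-methoxy oxygens sit next to the C4 carbonyl and can bind aluminium in a chelating way, so bromide removes just these two methyl groups, while AlBr3 tamed by MeCN leaves the non-chelating 7-, 8- and 4'-methyl ethers alone, a selectivity that is well established for 3,5,7,8-tetramethoxyflavones.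

**Compound list**
1 | 1,2,3,5-tetramethoxybenzene | COc1cc(OC)c(OC)c(OC)c1 | starting material
2 | N,2-dimethoxy-N-methylacetamide | COCC(=O)N(C)OC | starting material
3 | (2,3,4,6-tetramethoxyphenyl)lithium | [Li]c1c(OC)cc(OC)c(OC)c1OC | intermediate (not isolated)
4 | 2-methoxy-1-(2,3,4,6-tetramethoxyphenyl)ethan-1-one | COCC(=O)c1c(OC)cc(OC)c(OC)c1OC | intermediate
5 | 1-(2-hydroxy-3,4,6-trimethoxyphenyl)-2-methoxyethan-1-one | COCC(=O)c1c(O)c(OC)c(OC)cc1OC | intermediate
6 | (Z)-3-(dimethylamino)-1-(2-hydroxy-3,4,6-trimethoxyphenyl)-2-methoxyprop-2-en-1-one | CN(C)/C=C(\OC)C(=O)c1c(O)c(OC)c(OC)cc1OC | intermediate (not isolated)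
7 | 3,5,7,8-tetramethoxy-4H-chromen-4-one | COc1coc2c(OC)c(OC)cc(OC)c2c1=O | intermediate
8 | 2-iodo-5-methoxyphenol | COc1ccc(I)c(O)c1 | starting material
9 | chloro(3,5,7,8-tetramethoxy-4-oxo-4H-chromen-2-yl)zinc | COc1c([Zn]Cl)oc2c(OC)c(OC)cc(OC)c2c1=O | intermediate (not isolated)
10 | chlorozinc 2-iodo-5-methoxyphenolate | COc1ccc(I)c(O[Zn]Cl)c1 | intermediate (not isolated)
11 | chlorozinc 5-methoxy-2-(3,5,7,8-tetramethoxy-4-oxo-4H-chromen-2-yl)phenolate | COc1ccc(-c2oc3c(OC)c(OC)cc(OC)c3c(=O)c2OC)c(O[Zn]Cl)c1 | intermediate (not isolated)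
12 | 2-(2-hydroxy-4-methoxyphenyl)-3,5,7,8-tetramethoxy-4H-chromen-4-one | COc1ccc(-c2oc3c(OC)c(OC)cc(OC)c3c(=O)c2OC)c(O)c1 | intermediate
13 | 3,5,2'-trihydroxy-7,8,4'-trimethoxyflavone (achiral) | COc1ccc(-c2oc3c(OC)c(OC)cc(O)c3c(=O)c2O)c(O)c1 | target

**Total step count:** 5. **Longest linear sequence:** 5 (1 to 13; 2 and 8 are bought).

**Three steps most likely to fail**

**Step 4.** The risks are incomplete zincation of the electron-rich chromone, slow coupling of the electron-rich ortho-oxido iodide, and protodezincation. The fallback gives up the C2–C1' coupling and closes ring C last. It sets out from 5 and comes back at 12. Claisen–Schmidt condensation of 5 with commercial 2-(benzyloxy)-4-methoxybenzaldehyde (KOH, EtOH, 25 °C) gives (Z)-3-[2-(benzyloxy)-4-methoxyphenyl]-1-(2-hydroxy-3,4,6-trimethoxyphenyl)-2-methoxyprop-2-en-1-one F1. Oxidative cyclisation (I2 10 mol %, DMSO, 130 °C) gives 2-[2-(benzyloxy)-4-methoxyphenyl]-3,5,7,8-tetramethoxy-4H-chromen-4-one F2. Hydrogenolysis (H2, 10% Pd/C, EtOAc, rt) then gives 12.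

**Step 5.** The risks are that the 3-OMe group is left on or that the 8-OMe group is lost as well, giving mixtures at the last stage. The fallback moves the ether cleavage in front of the coupling and changes to benzyl ethers, so that the endgame is a neutral hydrogenolysis. It sets out from 7 and comes back at 13.
- AlBr3 in MeCN on 7 (no ring B present, over-cleaved material removed early) gives 3,5-dihydroxy-7,8-dimethoxy-4H-chromen-4-one F3.
- BnBr, K2CO3, DMF, 70 °C gives 3,5-bis(benzyloxy)-7,8-dimethoxy-4H-chromen-4-one F4.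
- TMPZnCl·LiCl in THF gives [3,5-bis(benzyloxy)-7,8-dimethoxy-4-oxo-4H-chromen-2-yl]zinc chloride F5.
- F5 couples with 10 under the catalyst of step 4 to give chlorozinc 2-[3,5-bis(benzyloxy)-7,8-dimethoxy-4-oxo-4H-chromen-2-yl]-5-methoxyphenolate F6.
- Acid work-up gives 3,5-bis(benzyloxy)-2-(2-hydroxy-4-methoxyphenyl)-7,8-dimethoxy-4H-chromen-4-one F7.
- H2, 10% Pd/C, EtOAc/MeOH gives 13.

**Step 2.** The risks are cleavage of the 6-OMe instead of the 2-OMe group, which would lead into the 5,6,7-series, or double cleavage. The fallback removes both ortho ethers on purpose and puts one back, so that selectivity comes from sterically governed O-alkylation instead of from dealkylation. It sets out from 4 and comes back at 5. BCl3 (3.5 equiv, CH2Cl2, 0 °C to rt) gives 1-(2,6-dihydroxy-3,4-dimethoxyphenyl)-2-methoxyethan-1-one F8. MeI (1.0 equiv), K2CO3, acetone, rt then methylates the open 6-OH, which is flanked by H. The 2-OH, buttressed by the 3-OMe group, stays locked in the hydrogen bond to the ketone, and the product is 5.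

**Further compounds**
F1 | step 4 | (Z)-3-[2-(benzyloxy)-4-methoxyphenyl]-1-(2-hydroxy-3,4,6-trimethoxyphenyl)-2-methoxyprop-2-en-1-one | CO/C(=C\c1ccc(OC)cc1OCc1ccccc1)C(=O)c1c(O)c(OC)c(OC)cc1OC
F2 | step 4 | 2-[2-(benzyloxy)-4-methoxyphenyl]-3,5,7,8-tetramethoxy-4H-chromen-4-one | COc1ccc(-c2oc3c(OC)c(OC)cc(OC)c3c(=O)c2OC)c(OCc2ccccc2)c1
F3 | step 5 | 3,5-dihydroxy-7,8-dimethoxy-4H-chromen-4-one | COc1cc(O)c2c(=O)c(O)coc2c1OC
F4 | step 5 | 3,5-bis(benzyloxy)-7,8-dimethoxy-4H-chromen-4-one | COc1cc(OCc2ccccc2)c2c(=O)c(OCc3ccccc3)coc2c1OC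
F5 | step 5 | [3,5-bis(benzyloxy)-7,8-dimethoxy-4-oxo-4H-chromen-2-yl]zinc chloride | COc1cc(OCc2ccccc2)c2c(=O)c(OCc3ccccc3)c([Zn]Cl)oc2c1OC
F6 | step 5 | chlorozinc 2-[3,5-bis(benzyloxy)-7,8-dimethoxy-4-oxo-4H-chromen-2-yl]-5-methoxyphenolate | COc1ccc(-c2oc3c(OC)c(OC)cc(OCc4ccccc4)c3c(=O)c2OCc2ccccc2)c(O[Zn]Cl)c1
F7 | step 5 | 3,5-bis(benzyloxy)-2-(2-hydroxy-4-methoxyphenyl)-7,8-dimethoxy-4H-chromen-4-one | COc1ccc(-c2oc3c(OC)c(OC)cc(OCc4ccccc4)c3c(=O)c2OCc2ccccc2)c(O)c1
F8 | step 2 | 1-(2,6-dihydroxy-3,4-dimethoxyphenyl)-2-methoxyethan-1-one | COCC(=O)c1c(O)cc(OC)c(OC)c1O
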